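The isochromene is disconnected in ring A across C4a–C8a and C5–C6. Ring A carries adjacent oxygens on C6 and C7 and is fused through C4a–C8a to pyran ring B (C1, O2, C3, C4). A 4-methoxyfuran can therefore supply C6, C7, C8, C8a and the C6 oxygen, and a terminal alkyne C4a and C5. One thermal intramolecular furan Diels–Alder reaction, followed by opening of the oxygen bridge, should build both rings and the C6 phenol in a single operation. Its precursor is a (Z)-2-(furfuryloxy)pent-2-en-4-yn-1-one whose enol ether double bond holds the alkyne next to the furan. O-Methylation then completes the target.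

Key step: step 8

Assumption: the target has no stereocentre, so the only configuration carried through the route is the Z double bond of 11 and 12; compounds 9 and 13 are racemic.

Step 1
Reactants: 1 methyl 4-bromofuran-2-carboxylate
Product: 2 methyl 4-methoxyfuran-2-carboxylate
Conditions: NaOMe (3 equiv), CuI (10 mol %), 1,10-phenanthroline (20 mol %), MeOH, 100 °C, sealed tube
Reagents that add atoms: sodium methoxide, [Na+].[O-]C
Why: Ullmann-type copper-catalysed C–O coupling of a heteroaryl bromide with methoxide should replace the bromine at furan C4; the 2-ester keeps the ring electron-poor and base-stable, and ester exchange with methoxide is degenerate.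

Step 2
Reactants: 2 methyl 4-methoxyfuran-2-carboxylate
Product: 3 (4-methoxyfuran-2-yl)methanol
Conditions: LiAlH4, THF, 0 °C; aqueous NaOH work-up; used directly
Reagents that add atoms: none
Why: Hydride reduction of an ester to the primary alcohol; the basic work-up and direct use should protect the acid-sensitive, electron-rich furfuryl alcohol.

Step 3
Reactants: 3 (4-methoxyfuran-2-yl)methanol; 4 2-chloro-N-methoxy-N-methylacetamide
Product: 5 N-methoxy-2-[(4-methoxyfuran-2-yl)methoxy]-N-methylacetamide
Conditions: NaH, THF, 0 °C; then 4, Bu4NI (cat.), 0 °C to rt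
Reagents that add atoms: none
Why: Williamson ether synthesis (SN2 displacement of chloride by the sodium alkoxide); the amide carbonyl does not react with the alkoxide, which avoids the carbonyl-addition side reactions of an α-haloketone.

Step 4
Reactants: 5 N-methoxy-2-[(4-methoxyfuran-2-yl)methoxy]-N-methylacetamide; 6 2,4-dimethoxyphenylmagnesium bromide
Product: 7 1-(2,4-dimethoxyphenyl)-2-[(4-methoxyfuran-2-yl)methoxy]ethan-1-one
Conditions: 6 (THF solution, 1.5 equiv), THF, 0 °C; aqueous NH4Cl
Reagents that add atoms: none
Why: Acyl substitution of an N-methoxy-N-methylamide by an aryl Grignard reagent should stop at the ketone, because the magnesium-chelated tetrahedral adduct persists until work-up.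

Step 5
Reactants: 7 1-(2,4-dimethoxyphenyl)-2-[(4-methoxyfuran-2-yl)methoxy]ethan-1-one; 8 3-(trimethylsilyl)prop-2-ynal
Product: 9 1-(2,4-dimethoxyphenyl)-3-hydroxy-2-[(4-methoxyfuran-2-yl)methoxy]-5-(trimethylsilyl)pent-4-yn-1-one (racemic mixture of both diastereomers)
Conditions: LiN(SiMe3)2, THF, −78 °C; then 8, −78 °C; AcOH quench at −78 °C
Reagents that add atoms: none
Why: Directed aldol addition: the only enolisable position of 7 (the oxygen-bearing CH2) is deprotonated and adds 1,2 to the ynal at low temperature; the two new stereocentres (C2, C3) are left uncontrolled because step 6 removes both.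

Step 6
Reactants: 9 1-(2,4-dimethoxyphenyl)-3-hydroxy-2-[(4-methoxyfuran-2-yl)methoxy]-5-(trimethylsilyl)pent-4-yn-1-one
Product: 11 (Z)-1-(2,4-dimethoxyphenyl)-2-[(4-methoxyfuran-2-yl)methoxy]-5-(trimethylsilyl)pent-2-en-4-yn-1-one, via aldol methanesulfonate 10 (not isolated)
Conditions: MsCl, Et3N, CH2Cl2, −10 °C; then DBU, 0 °C to rt
Reagents that add atoms: none
Why: O-Sulfonylation followed by E1cB elimination through the ketone enolate should give the conjugated enynone with the alkynyl group anti to the bulky aroyl group and syn to the ether oxygen (Z), the geometry of least allylic strain, while erasing both stereocentres of 9.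

Step 7
Reactants: 11 (Z)-1-(2,4-dimethoxyphenyl)-2-[(4-methoxyfuran-2-yl)methoxy]-5-(trimethylsilyl)pent-2-en-4-yn-1-one
Product: 12 (Z)-1-(2,4-dimethoxyphenyl)-2-[(4-methoxyfuran-2-yl)methoxy]pent-2-en-4-yn-1-one
Conditions: Bu4NF, AcOH (1 equiv each), THF, 0 °C; used promptly
Reagents that add atoms: none
Why: Fluoride-induced protodesilylation of an alkynylsilane; the acetic acid buffer should keep the ynenone free from base-induced conjugate addition, and the Z geometry is not touched.

Step 8
Reactants: 12 (Z)-1-(2,4-dimethoxyphenyl)-2-[(4-methoxyfuran-2-yl)methoxy]pent-2-en-4-yn-1-one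
Product: 14 (2,4-dimethoxyphenyl)(6-hydroxy-7-methoxy-1H-isochromen-3-yl)methanone, via 6,8a-epoxy-bridged cycloadduct 13 (not isolated)
Conditions: PhMe (0.01 M, degassed), BHT (5 mol %), 110 °C; then PPTS (5 mol %), rt
Reagents that add atoms: none
Why: Heating should let the electron-rich 4-methoxyfuran add as the diene across the tethered alkyne in a normal-demand, asynchronous [4+2] cycloaddition: the most nucleophilic furan α-carbon (the CH next to the methoxy-bearing carbon, future C6) bonds to the electrophilic terminal carbon of the ynenone (C5), and the substituted furan α-carbon (C8a) bonds to the inner alkyne carbon (C4a). The closest known reaction type is the intramolecular Diels–Alder reaction of furans with tethered alkynes, in which the 7-oxanorbornadiene opens to a phenol. Ring B closes as the tether ring of the cycloaddition, a six-membered ring completed by the C4a–C8a bond across the four-atom link C1–O2–C3=C4, and ring A closes as the cycloaddition ring itself and becomes benzenoid when the oxygen bridge of 13 breaks. No stereocentre survives: the two bridgehead centres of 13 form as a racemate, are tied to each other by the bridge and are lost on aromatisation. The step needs the alkyne on the same side of C3=C4 as O2, which the Z geometry set in step 6 secures and which also keeps the alkyne away from the ketone oxygen. It also needs the bridge to break at C8a–O and not at C6–O, which the C7 methoxy group secures by stabilising the C8a allyl cation as a vinylogous oxocarbenium ion, while C6 keeps the hydrogen that is lost in the final tautomerisation to the C6 phenol (completed by the trace of PPTS if the adduct persists).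

Step 9
Reactants: 14 (2,4-dimethoxyphenyl)(6-hydroxy-7-methoxy-1H-isochromen-3-yl)methanone
Product: 15 (2,4-dimethoxyphenyl)(6,7-dimethoxy-1H-isochromen-3-yl)methanone
Conditions: MeI, K2CO3, acetone, 40 °C
Reagents that add atoms: iodomethane, CI
Why: Williamson O-methylation of the phenoxide (SN2); the ketone has no enolisable α-hydrogen and neither C1 nor C4 is acidic enough to compete under carbonate.

Compound list
1 | methyl 4-bromofuran-2-carboxylate | COC(=O)c1cc(Br)co1 | starting material
2 | methyl 4-methoxyfuran-2-carboxylate | COC(=O)c1cc(OC)co1 | intermediate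
3 | (4-methoxyfuran-2-yl)methanol | COc1coc(CO)c1 | intermediate
4 | 2-chloro-N-methoxy-N-methylacetamide | CON(C)C(=O)CCl | starting material
5 | N-methoxy-2-[(4-methoxyfuran-2-yl)methoxy]-N-methylacetamide | CON(C)C(=O)COCc1cc(OC)co1 | intermediate
6 | 2,4-dimethoxyphenylmagnesium bromide | COc1ccc([Mg]Br)c(OC)c1 | starting material
7 | 1-(2,4-dimethoxyphenyl)-2-[(4-methoxyfuran-2-yl)methoxy]ethan-1-one | COc1ccc(C(=O)COCc2cc(OC)co2)c(OC)c1 | intermediate
8 | 3-(trimethylsilyl)prop-2-ynal | C[Si](C)(C)C#CC=O | starting material
9 | 1-(2,4-dimethoxyphenyl)-3-hydroxy-2-[(4-methoxyfuran-2-yl)methoxy]-5-(trimethylsilyl)pent-4-yn-1-one (racemic, C2/C3 diastereomer mixture, configuration not controlled) | COc1ccc(C(=O)C(OCc2cc(OC)co2)C(O)C#C[Si](C)(C)C)c(OC)c1 | intermediate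
10 | 1-(2,4-dimethoxyphenyl)-2-[(4-methoxyfuran-2-yl)methoxy]-1-oxo-5-(trimethylsilyl)pent-4-yn-3-yl methanesulfonate (diastereomer mixture) | COc1ccc(C(=O)C(OCc2cc(OC)co2)C(OS(C)(=O)=O)C#C[Si](C)(C)C)c(OC)c1 | intermediate (not isolated)
11 | (Z)-1-(2,4-dimethoxyphenyl)-2-[(4-methoxyfuran-2-yl)methoxy]-5-(trimethylsilyl)pent-2-en-4-yn-1-one | C[Si](C)(C)C#C/C=C(\OCc1cc(OC)co1)C(=O)c1ccc(OC)cc1OC | intermediate
12 | (Z)-1-(2,4-dimethoxyphenyl)-2-[(4-methoxyfuran-2-yl)methoxy]pent-2-en-4-yn-1-one | C#C/C=C(\OCc1cc(OC)co1)C(=O)c1ccc(OC)cc1OC | intermediate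
13 | (2,4-dimethoxyphenyl)(7-methoxy-1H,6H-6,8a-epoxyisochromen-3-yl)methanone (7-oxanorbornadiene cycloadduct; racemic, one enantiomer drawn, bridgeheads linked cis by the oxygen bridge) | COC1=C[C@]23COC(C(=O)c4ccc(OC)cc4OC)=CC2=C[C@H]1O3 | intermediate (not isolated)
14 | (2,4-dimethoxyphenyl)(6-hydroxy-7-methoxy-1H-isochromen-3-yl)methanone | COc1ccc(C(=O)C2=Cc3cc(O)c(OC)cc3CO2)c(OC)c1 | intermediate
15 | (2,4-dimethoxyphenyl)(6,7-dimethoxy-1H-isochromen-3-yl)methanone | COc1ccc(C(=O)C2=Cc3cc(OC)c(OC)cc3CO2)c(OC)c1 | target

Total step count: 9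
Longest linear sequence: 9 steps (1 to 15)

Steps most likely to fail

Step 8. The cycloaddition may be outrun by [3,3]-sigmatropic rearrangement of the furfuryl vinyl ether or by oligomerisation of the terminal ynenone, or the bridged adduct may revert before it opens. The fallback gives up the furan and closes ring B on a benzene that already carries the C6 and C7 methoxy groups. It sets out from 4 and comes back at 15. Purchased (2-bromo-4,5-dimethoxyphenyl)methanol is alkylated with 4 (NaH, THF) to give 2-[(2-bromo-4,5-dimethoxyphenyl)methoxy]-N-methoxy-N-methylacetamide F1. Addition of 6 (THF, 0 °C) gives 2-[(2-bromo-4,5-dimethoxyphenyl)methoxy]-1-(2,4-dimethoxyphenyl)ethan-1-one F2. α-Methylenation (paraformaldehyde, i-Pr2NH·CF3CO2H, THF, reflux) gives 2-[(2-bromo-4,5-dimethoxyphenyl)methoxy]-1-(2,4-dimethoxyphenyl)prop-2-en-1-one F3. A 6-endo intramolecular Heck reaction (Pd(OAc)2, P(o-tol)3, Et3N, MeCN, 80 °C) should then join the aryl carbon to the terminal alkene carbon (C4a–C4) and, after β-hydride elimination, give 15 directly.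

Step 6. The elimination may give a mixture of double-bond isomers, or the propargylic sulfonate may be diverted by substitution with chloride before the enolate expels it. The fallback forms the double bond by olefination instead; it sets out from 3 and comes back at 11. Alkoxide formation from 3 (NaH, THF) and alkylation with diethyl (tosyloxymethyl)phosphonate gives diethyl {[(4-methoxyfuran-2-yl)methoxy]methyl}phosphonate F4. Deprotonation (LiN(i-Pr)2, THF, −78 °C) and acylation with methyl 2,4-dimethoxybenzoate gives diethyl {2-(2,4-dimethoxyphenyl)-1-[(4-methoxyfuran-2-yl)methoxy]-2-oxoethyl}phosphonate F5. A Horner–Wadsworth–Emmons reaction with 8 (LiCl, DBU, MeCN, 0 °C) should then give 11, the stabilised ketophosphonate placing the alkynyl group trans to the aroyl group.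

Step 1. C–O coupling at the β-position of the furan may be slow, so that protodebromination and ester cleavage take over. The fallback brings in the oxygen through boron; it sets out from 1 and comes back at 2. Miyaura borylation (B2pin2, Pd(dppf)Cl2, KOAc, dioxane, 80 °C) gives methyl 4-(4,4,5,5-tetramethyl-1,3,2-dioxaborolan-2-yl)furan-2-carboxylate F6. Oxidation (NaBO3·4H2O, THF–water, rt) gives methyl 4-hydroxyfuran-2-carboxylate F7. O-Methylation (Me2SO4, K2CO3, acetone) should then give 2.

Further compounds
F1 | step 8 | 2-[(2-bromo-4,5-dimethoxyphenyl)methoxy]-N-methoxy-N-methylacetamide | CON(C)C(=O)COCc1cc(OC)c(OC)cc1Br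
F2 | step 8 | 2-[(2-bromo-4,5-dimethoxyphenyl)methoxy]-1-(2,4-dimethoxyphenyl)ethan-1-one | COc1ccc(C(=O)COCc2cc(OC)c(OC)cc2Br)c(OC)c1
F3 | step 8 | 2-[(2-bromo-4,5-dimethoxyphenyl)methoxy]-1-(2,4-dimethoxyphenyl)prop-2-en-1-one | COc1ccc(C(=O)C(=C)OCc2cc(OC)c(OC)cc2Br)c(OC)c1
F4 | step 6 | diethyl {[(4-methoxyfuran-2-yl)methoxy]methyl}phosphonate | CCOP(=O)(OCC)COCc1cc(OC)co1
F5 | step 6 | diethyl {2-(2,4-dimethoxyphenyl)-1-[(4-methoxyfuran-2-yl)methoxy]-2-oxoethyl}phosphonate (racemic) | CCOP(=O)(OCC)C(OCc1cc(OC)co1)C(=O)c1ccc(OC)cc1OC
F6 | step 1 | methyl 4-(4,4,5,5-tetramethyl-1,3,2-dioxaborolan-2-yl)furan-2-carboxylate | COC(=O)c1cc(B2OC(C)(C)C(C)(C)O2)co1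
F7 | step 1 | methyl 4-hydroxyfuran-2-carboxylate | COC(=O)c1cc(O)co1
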